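Remark (assumptions): cembrane numbering is used for all atoms. C1 is the ring-fusion CH that bears C15. C2 is a CH2 and C3/C4 are the epoxide carbons (C18 is the methyl on C4). C5 is a CH2, C6=C7 is the alkene, and C8 is the carbinol carbon (C19 is its methyl). C9–C11 are CH2 groups, C12 is a CH (C20 is its methyl), C13 is CH–OAc, and C14 is the ring-fusion CH–O. C15=C17 is the exocyclic methylene and C16 is the lactone carbonyl. Compounds 1, 6 and 10 are taken as commercial.

## Analysis of the target

- **Ring system.** Target 27 is a cembranolide. A 14-membered carbocycle (C1–C14) is cis-fused along C1–C14 to an α-methylene-γ-butyrolactone (O–C14–C1–C15(=C17H2)–C16=O).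
- **Stereocentres.** There are seven, (1S,3R,4R,8R,12S,13R,14R), and they fall into three groups.
  - The contiguous tetrad C12–C13–C14–C1. C20, the acetoxy group and the lactone oxygen are all syn along the zigzag, and H1/H14 are cis.
  - The trisubstituted epoxide C3–C4, with C2 and C5 trans.
  - The isolated tertiary allylic carbinol C8, next to the E alkene C6=C7.
- **No relay between groups.** The groups are separated by CH2 spacers (C2, C5, C9–C11), so no group can pass stereochemical information to the next.
- **Sensitive groups.**
  - The C15=C17 Michael acceptor.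
  - The tertiary allylic alcohol, which ionises in acid.
  - The acid-labile epoxide.
  - The O13 acetate and O14 lactone, which are base-labile and can exchange acyl groups.
- **Main difficulty.** A 14-membered ring must be closed without conformational help, and the crowded cis ring fusion with its syn,syn relation to C13 must be made at the same place.
- **The feature that invites the chosen move.** The C1–C14 bond belongs to both rings. It sits between the C13 oxygen and the exocyclic C15=C17 double bond. The array HO–C13 / O–C14 / C1–C15(=C17H2)–C16O2 is the exact retron of a 2-(alkoxycarbonyl)allyl metal adding through its substituted terminus to an α-hydroxy aldehyde.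
- **Consequence.** One bond formation can close the macrocycle, trigger the lactone closure and set C1 and C14 from C13.

## Retrosynthetic reasoning

**27 ⇒ 26 (cut C3–O and C4–O).** The epoxide goes in last. In an open chain it would lie γ,δ to the enoate and next to the allyl metal, where it invites vinylogous elimination or 3-exo attack. In 26, C3=C4 is the only electron-rich trisubstituted alkene, so an electrophilic, catalyst-controlled oxygen transfer should find it. The forward step must deliver oxygen to one face only and leave C6=C7 and C15=C17 alone.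

**26 ⇒ 25 (cut the O13–acyl bond).** The C13 hydroxyl must be free in the key step because it is the controlling element there. Acetylation therefore follows ring closure. It only has to tell a secondary alcohol from the tertiary C8 alcohol.

**25 ⇒ 22 (cut C1–C14 and O14–C16; key disconnection).**
- Both rings are opened at their shared bond. The product is an acyclic chain with an α-hydroxy aldehyde (C13/C14) at one end and a 2-(bromomethyl)enoate (C17–C15(C16)=C1) at the other.
- No other cut removes two rings and two stereocentres at once.
- The precursor keeps only three stereocentres (C8, C12, C13), which are far apart and can each be set independently.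
- The forward reaction must close a 14-membered ring, react through C1 rather than C17, give 13,14-syn and 1,14-syn, and end in the five-membered lactone.

**22 ⇒ 21 ⇒ 20 + 9 (cut C6=C7).**
- This cut splits the skeleton into two ten-carbon halves.
- It needs no functional handle beyond two terminal alkenes.
- It places the new alkene next to the fully substituted C8, which should enforce E geometry and suppress self-metathesis of 20.
- The silyl ether on O13 in 21 is only a carrier for the labile α-hydroxy aldehyde and is removed just before ring closure.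

**9 ⇒ 8 ⇒ 5 + 6, and 5 ⇒ 4 ⇒ 1 (cut C17–Br with allylic shift, then C1–C15, then C2–C3 and C4–C18).**
- The bromide comes from the Baylis–Hillman-type carbinol 8 by SN2' substitution. This erases the C1 carbinol centre, so 8 may be racemic.
- 8 comes from an α-metallated acrylate made from 6 and the β,γ-unsaturated aldehyde 5.
- The E-trisubstituted alkene C3=C4 of 4 is set in one step by syn-methylmetallation of the alkyne in 1, followed by trapping with a two-carbon epoxide.

**20 ⇒ 19 ⇒ 18 ⇒ 17 ⇒ 16 ⇒ 15 ⇒ 14 ⇒ 13 ⇒ 10 (cut C7=CH2, C9–H, the C8/C9–O bonds, C7–O and C13–O).**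
- Compound 10 already holds C7–C14, C19 and C20, with C12 in the correct configuration.
- C13 is oxygenated by enamine catalysis.
- C8 is built from the isopropylidene end in three moves: E-selective allylic oxidation (15), catalytic asymmetric epoxidation of the allylic alcohol (16), and hydride opening at the less substituted C9 (17).
- Oxidation and methylenation then give the vinyl carbinol 19. A direct oxidation of the primary silyl ether gives 20.

## Alternatives that were turned down

Alternative 1: the textbook cut at C6=C7, closed by ring-closing metathesis of the fully decorated seco-diene A1 to give 27.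
- The forward key step joins a vinyl group on the fully substituted C8 to the allyl group on C4.
- This closure forms no stereocentre.
- Nothing in the structure secures the E geometry in a 14-membered ring.
- The 1,1-disubstituted acrylate C15=C17 is left exposed to the carbene.
- All seven stereocentres, the cis lactone and the epoxide must already be present in A1. The hardest bond, C1–C14, would then be made intermolecularly between two advanced pieces, and the ring closure simplifies very little.

Alternative 2: cut at C13–C14, closed by a reductive pinacol macrocyclisation of dialdehyde A2 with low-valent titanium or samarium to give 24.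
- The step would form the ring and both carbinol centres.
- C1 in A2 is α to an aldehyde and allylic to the acrylate, so epimerisation and migration into conjugation are built into the substrate.
- The reductant also attacks the acrylate and the allylic C8–O bond.
- No element in A2 distinguishes syn from anti coupling or one pair of faces from the other.
- C1 would have to be set beforehand by a separate asymmetric step.

Alternative 3: the biomimetic cut, a late Schenck ene reaction of singlet oxygen with the Δ7 cembranolide A3 to give hydroperoxide A4, which is then reduced to 27.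
- The step would copy the presumed origin of the C6=C7/C8–OH unit.
- C7=C8 has three sets of allylic hydrogens (C6, C9, C19). The preference for abstraction on the more crowded side does not separate C6 from C19, so the 7-hydroperoxy-Δ8(19) isomer competes.
- The face of attack, and with it C8, is left to the ring conformation.
- A3 poses the same macrocyclisation problem as 27, so the step adds risk without removing work.

Key step: step 15

## Steps

Step 1
Reactants: 1 pent-1-en-4-yne
Product: 4 (3E)-4-methylhepta-3,6-dien-1-ol, via alkenylalane 2 (not isolated), via lithium alanate 3 (not isolated)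
Conditions: Me3Al, Cp2ZrCl2 (cat.), CH2Cl2, 0 °C to rt; n-BuLi, hexane, 0 °C; oxirane, THF, −30 °C to rt; aq. work-up
Reagents that add atoms: trimethylaluminium, C[Al](C)C; oxirane, C1CO1
Why: Negishi carboalumination adds methyl and aluminium syn across the terminal alkyne (methyl to the internal carbon), which fixes the E geometry of C3=C4; the isolated terminal alkene reacts far more slowly. The derived ate complex opens the epoxide with retention of alkene geometry.

Step 2
Reactants: 4 (3E)-4-methylhepta-3,6-dien-1-ol
Product: 5 (3E)-4-methylhepta-3,6-dienal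
Conditions: Dess–Martin periodinane, NaHCO3, CH2Cl2, 0 °C; used without chromatography
Reagents that add atoms: none
Why: Buffered Dess–Martin oxidation is fast and neutral, so the β,γ-unsaturated aldehyde should form without migration of C3=C4 into conjugation.

Step 3
Reactants: 6 methyl propiolate; 5 (3E)-4-methylhepta-3,6-dienal
Product: 8 methyl (5E)-3-hydroxy-6-methyl-2-methylidenenona-5,8-dienoate (racemic at the carbinol), via vinylalane 7 (not isolated)
Conditions: 6, DIBAL-H, NMO, THF, 0 °C; then 5, 0 °C to rt; aq. work-up
Reagents that add atoms: none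
Why: Hydroalumination of the propiolate puts aluminium on the α-carbon, and the α-metallated acrylate 7 adds 1,2 to the aldehyde (vinylalumination). This gives the Morita–Baylis–Hillman-type adduct without the amine and the long reaction time that 5 would not survive. The C1 carbinol is left racemic on purpose, because step 4 erases it.

Step 4
Reactants: 8 methyl (5E)-3-hydroxy-6-methyl-2-methylidenenona-5,8-dienoate
Product: 9 methyl (2Z,5E)-2-(bromomethyl)-6-methylnona-2,5,8-trienoate
Conditions: NBS, Me2S, CH2Cl2, 0 °C to rt
Reagents that add atoms: N-bromosuccinimide, O=C1CCC(=O)N1Br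
Why: Corey–Kim-type activation turns the hydroxyl into an alkoxysulfonium leaving group, and bromide attacks C17 in an SN2' reaction, the usual course for Baylis–Hillman alcohols. The isomer with the C2 chain trans to the ester (2Z) is favoured because it minimises allylic strain.

Step 5
Reactants: 10 (S)-citronellal
Product: 13 (2R,3S)-3,7-dimethyloct-6-ene-1,2-diol, via aminoxy aldehyde 11 (not isolated), via aminoxy alcohol 12 (not isolated)
Conditions: PhNO, L-proline (cat.), CHCl3, 4 °C; NaBH4, EtOH, 0 °C; Zn, AcOH, rt
Reagents that add atoms: nitrosobenzene, O=Nc1ccccc1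
Why: In the proline-catalysed α-aminoxylation the enamine of 10 attacks the nitroso oxygen on the face fixed by L-proline, which should give 13R under catalyst control next to the existing C12 centre. Immediate hydride reduction prevents epimerisation, and zinc cleaves the N–O bond without touching the alkene.

Step 6
Reactants: 13 (2R,3S)-3,7-dimethyloct-6-ene-1,2-diol
Product: 14 (2R,3S)-3,7-dimethyl-1,2-bis(triethylsilyloxy)oct-6-ene
Conditions: TESCl, imidazole, CH2Cl2, 0 °C to rt
Reagents that add atoms: chlorotriethylsilane, CC[Si](Cl)(CC)CC
Why: Standard silylation. Triethylsilyl is chosen because the primary ether can later be oxidised directly (step 12) and the secondary one comes off under buffered fluoride (step 14).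

Step 7
Reactants: 14 (2R,3S)-3,7-dimethyl-1,2-bis(triethylsilyloxy)oct-6-ene
Product: 15 (2E,6S,7R)-2,6-dimethyl-7,8-bis(triethylsilyloxy)oct-2-en-1-ol
Conditions: SeO2 (cat.), t-BuOOH, CH2Cl2, 0 °C to rt
Reagents that add atoms: tert-butyl hydroperoxide, CC(C)(C)OO; selenium dioxide (catalytic oxygen carrier), O=[Se]=O
Why: Riley-type allylic oxidation (ene reaction followed by a [2,3] shift) of an isopropylidene group selectively hydroxylates the methyl trans to the chain, which gives the E allylic alcohol and turns that methyl into C7.

Step 8
Reactants: 15 (2E,6S,7R)-2,6-dimethyl-7,8-bis(triethylsilyloxy)oct-2-en-1-ol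
Product: 16 [(2S,3S)-2-methyl-3-{(3S,4R)-3-methyl-4,5-bis(triethylsilyloxy)pentyl}oxiran-2-yl]methanol
Conditions: Ti(Oi-Pr)4 (cat.), L-(+)-DET (cat.), t-BuOOH, 4 Å MS, CH2Cl2, −20 °C
Reagents that add atoms: tert-butyl hydroperoxide, CC(C)(C)OO
Why: Sharpless asymmetric epoxidation of an E-2-methyl allylic alcohol is a favourable substrate class. L-(+)-tartrate delivers oxygen to the face that gives the (2S,3S)-epoxide, and this fixes the C8–O bond in the sense needed for 8R, independently of the remote centres.

Step 9
Reactants: 16 [(2S,3S)-2-methyl-3-{(3S,4R)-3-methyl-4,5-bis(triethylsilyloxy)pentyl}oxiran-2-yl]methanol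
Product: 17 (2R,6S,7R)-2,6-dimethyl-7,8-bis(triethylsilyloxy)octane-1,2-diol
Conditions: LiAlH4, Et2O, 0 °C
Reagents that add atoms: none
Why: Hydride opens the epoxide by SN2 attack at the less substituted carbon C9, because C8 is fully substituted. The C8–O bond is not touched, so the tertiary alcohol keeps its configuration (8R).

Step 10
Reactants: 17 (2R,6S,7R)-2,6-dimethyl-7,8-bis(triethylsilyloxy)octane-1,2-diol
Product: 18 (2R,6S,7R)-2-hydroxy-2,6-dimethyl-7,8-bis(triethylsilyloxy)octanal
Conditions: SO3·pyridine, DMSO, Et3N, CH2Cl2, 0 °C
Reagents that add atoms: none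
Why: Parikh–Doering oxidation converts the free primary alcohol into the aldehyde without glycol cleavage. It leaves the tertiary alcohol and both silyl ethers intact, and C8 has no α-hydrogen to lose.

Step 11
Reactants: 18 (2R,6S,7R)-2-hydroxy-2,6-dimethyl-7,8-bis(triethylsilyloxy)octanal
Product: 19 (3R,7S,8R)-3,7-dimethyl-8,9-bis(triethylsilyloxy)non-1-en-3-ol
Conditions: Ph3PCH3Br, KHMDS (excess ylide), THF, −78 to 0 °C
Reagents that add atoms: methyltriphenylphosphonium bromide, C[P+](c1ccccc1)(c1ccccc1)c1ccccc1.[Br-]
Why: Wittig methylenation gives the vinyl carbinol. One extra equivalent of ylide covers the free tertiary hydroxyl, and no stereocentre is at risk.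

Step 12
Reactants: 19 (3R,7S,8R)-3,7-dimethyl-8,9-bis(triethylsilyloxy)non-1-en-3-ol
Product: 20 (2R,3S,7R)-7-hydroxy-3,7-dimethyl-2-(triethylsilyloxy)non-8-enal
Conditions: (COCl)2, DMSO, CH2Cl2, −78 to −40 °C; Et3N, −78 to 0 °C
Reagents that add atoms: none
Why: Under Swern conditions the activated sulfoxide attacks the less hindered primary triethylsilyl ether and oxidises it directly to the aldehyde. The secondary silyl ether and the tertiary alcohol are left alone, which saves a separate deprotection.

Step 13
Reactants: 20 (2R,3S,7R)-7-hydroxy-3,7-dimethyl-2-(triethylsilyloxy)non-8-enal; 9 methyl (2Z,5E)-2-(bromomethyl)-6-methylnona-2,5,8-trienoate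
Product: 21 methyl (2Z,5E,8E,10R,14S,15R)-2-(bromomethyl)-10-hydroxy-6,10,14-trimethyl-16-oxo-15-(triethylsilyloxy)hexadeca-2,5,8-trienoate
Conditions: Hoveyda–Grubbs II (cat.), 1,4-benzoquinone (cat.), CH2Cl2, 40 °C
Reagents that add atoms: none
Why: This olefin cross metathesis pairs a rapidly exchanging terminal alkene (9) with a hindered free tertiary allylic alcohol that does not homodimerise (20), which is the selective combination, and the bulk at C8 enforces the E alkene. The trisubstituted alkenes of 9 are inert, and the E geometry of C3=C4 makes a six-membered ring closure within 9 geometrically impossible.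

Step 14
Reactants: 21 methyl (2Z,5E,8E,10R,14S,15R)-2-(bromomethyl)-10-hydroxy-6,10,14-trimethyl-16-oxo-15-(triethylsilyloxy)hexadeca-2,5,8-trienoate
Product: 22 methyl (2Z,5E,8E,10R,14S,15R)-2-(bromomethyl)-10,15-dihydroxy-6,10,14-trimethyl-16-oxohexadeca-2,5,8-trienoate
Conditions: HF·pyridine, pyridine, THF, 0 °C; used crude
Reagents that add atoms: none
Why: Buffered fluoride removes the secondary silyl ether without acid strong enough to ionise the tertiary allylic alcohol and without base that could epimerise C13 or displace the bromide. The α-hydroxy aldehyde is taken on at once.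

Step 15
Reactants: 22 methyl (2Z,5E,8E,10R,14S,15R)-2-(bromomethyl)-10,15-dihydroxy-6,10,14-trimethyl-16-oxohexadeca-2,5,8-trienoate
Product: 25 (1S,3E,6E,8R,12S,13R,14R)-8,13-dihydroxycembra-3,6,15(17)-trien-16,14-olide, via allylindium 23 (not isolated), via hydroxy ester 24 (not isolated)
Conditions: In powder, THF–H2O (1:1), rt, 22 added by syringe pump (final ca. 1 mM); then PPTS (cat.), CH2Cl2, rt
Reagents that add atoms: none
Why: Indium inserts into the allylic C17–Br bond to give the 2-(methoxycarbonyl)allylindium 23, whose E and Z forms interconvert by 1,3-metallotropic shift, so the geometry of 9 and the erased carbinol centre of 8 do not matter and the step is stereoconvergent. 23 adds through its substituted terminus C1 (SE2') to the C14 aldehyde in a chair-like six-membered transition state, which forms C1–C14, moves the double bond to C15=C17 and closes the 14-membered carbocycle in a 14-exo-trig mode to give 24. The closest known reaction types are the aqueous indium Barbier coupling of 2-(bromomethyl)alk-2-enoates with α-hydroxy aldehydes and the metal-mediated cyclisation of ω-formyl 2-(bromomethyl)acrylates to carbocycle-fused α-methylene lactones, large rings included. C14 is controlled by C13: the free C13 hydroxyl and the aldehyde oxygen chelate indium(III) in water, and the allyl group attacks the chelate on the face away from the C12 branch, which gives the 13,14-syn diol (14R). C1 is controlled by the chair: the more stable allylindium has the C2 chain cis to CH2In and trans to the ester, so the chain sits axial and the C1/C14 relation comes out syn (1S, H1 and H14 cis). The C14 oxygen then attacks the C16 ester (5-exo-trig acyl substitution, loss of methanol) to give the cis-fused lactone 25, and this five-membered closure through O14 should outrun the six-membered one through O13. The step needs ring closure over oligomerisation (slow addition, high dilution), attack through C1 rather than C17 (the normal mode of substituted allylindiums; the other mode would need a 16-membered ring without the chelated chair), and tolerance of the tertiary allylic alcohol, the skipped diene and the ester, all of which are inert to indium in neutral water.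

Step 16
Reactants: 25 (1S,3E,6E,8R,12S,13R,14R)-8,13-dihydroxycembra-3,6,15(17)-trien-16,14-olide
Product: 26 (1S,3E,6E,8R,12S,13R,14R)-13-acetoxy-8-hydroxycembra-3,6,15(17)-trien-16,14-olide
Conditions: Ac2O, pyridine, DMAP (cat.), CH2Cl2, 0 °C
Reagents that add atoms: acetic anhydride, CC(=O)OC(C)=O
Why: Only the secondary C13 hydroxyl is acylated, because the tertiary C8 hydroxyl is too hindered under these conditions. Low temperature and a short reaction time limit acyl exchange between O13 and O14.

Step 17
Reactants: 26 (1S,3E,6E,8R,12S,13R,14R)-13-acetoxy-8-hydroxycembra-3,6,15(17)-trien-16,14-olide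
Product: 27 (1S,3R,4R,6E,8R,12S,13R,14R)-13-acetoxy-3,4-epoxy-8-hydroxycembra-6,15(17)-dien-16,14-olide (target)
Conditions: D-fructose-derived Shi ketone (cat.), Oxone, K2CO3, Bu4NHSO4 (cat.), MeCN–DMM/aq. borate–EDTA buffer, −5 °C
Reagents that add atoms: potassium peroxymonosulfate (Oxone), [K+].[O-]S(=O)(=O)OO
Why: In the Shi epoxidation the electrophilic chiral dioxirane picks the most electron-rich alkene. That is trisubstituted C3=C4, ahead of C6=C7 (disubstituted, deactivated by the allylic hydroxyl, shielded by C8) and the electron-poor C15=C17. The spiro transition state of the D-fructose-derived catalyst gives (R,R)-epoxides from E alkenes, i.e. 3R,4R, and the syn oxygen transfer keeps C2 and C5 trans.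

## Compound list

1 | pent-1-en-4-yne | C=CCC#C | starting material
2 | dimethyl[(1E)-2-methylpenta-1,4-dien-1-yl]alane | C=CC/C(C)=C/[Al](C)C | intermediate
3 | lithium butyl(dimethyl)[(1E)-2-methylpenta-1,4-dien-1-yl]alanate | [Li+].C=CC/C(C)=C/[Al-](C)(C)CCCC | intermediate
4 | (3E)-4-methylhepta-3,6-dien-1-ol | OCC/C=C(\C)CC=C | intermediate
5 | (3E)-4-methylhepta-3,6-dienal | O=CC/C=C(\C)CC=C | intermediate
6 | methyl propiolate | C#CC(=O)OC | starting material
7 | methyl 2-(diisobutylalumanyl)prop-2-enoate | C=C(C(=O)OC)[Al](CC(C)C)CC(C)C | intermediate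
8 | methyl (5E)-3-hydroxy-6-methyl-2-methylidenenona-5,8-dienoate (racemic) | C=CC/C(C)=C/CC(O)C(=C)C(=O)OC | intermediate
9 | methyl (2Z,5E)-2-(bromomethyl)-6-methylnona-2,5,8-trienoate | C=CC/C(C)=C/C/C=C(\CBr)C(=O)OC | intermediate
10 | (S)-citronellal, (3S)-3,7-dimethyloct-6-enal | O=CC[C@@H](C)CCC=C(C)C | starting material
11 | (2R,3S)-3,7-dimethyl-2-[(phenylamino)oxy]oct-6-enal | O=C[C@H](ONc1ccccc1)[C@@H](C)CCC=C(C)C | intermediate
12 | (2R,3S)-3,7-dimethyl-2-[(phenylamino)oxy]oct-6-en-1-ol | OC[C@H](ONc1ccccc1)[C@@H](C)CCC=C(C)C | intermediate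
13 | (2R,3S)-3,7-dimethyloct-6-ene-1,2-diol | OC[C@H](O)[C@@H](C)CCC=C(C)C | intermediate
14 | (2R,3S)-3,7-dimethyl-1,2-bis(triethylsilyloxy)oct-6-ene | CC[Si](CC)(CC)OC[C@H](O[Si](CC)(CC)CC)[C@@H](C)CCC=C(C)C | intermediate
15 | (2E,6S,7R)-2,6-dimethyl-7,8-bis(triethylsilyloxy)oct-2-en-1-ol | CC[Si](CC)(CC)OC[C@H](O[Si](CC)(CC)CC)[C@@H](C)CC/C=C(\C)CO | intermediate
16 | [(2S,3S)-2-methyl-3-{(3S,4R)-3-methyl-4,5-bis(triethylsilyloxy)pentyl}oxiran-2-yl]methanol | CC[Si](CC)(CC)OC[C@H](O[Si](CC)(CC)CC)[C@@H](C)CC[C@@H]1O[C@@]1(C)CO | intermediate
17 | (2R,6S,7R)-2,6-dimethyl-7,8-bis(triethylsilyloxy)octane-1,2-diol | CC[Si](CC)(CC)OC[C@H](O[Si](CC)(CC)CC)[C@@H](C)CCC[C@@](C)(O)CO | intermediate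
18 | (2R,6S,7R)-2-hydroxy-2,6-dimethyl-7,8-bis(triethylsilyloxy)octanal | CC[Si](CC)(CC)OC[C@H](O[Si](CC)(CC)CC)[C@@H](C)CCC[C@@](C)(O)C=O | intermediate
19 | (3R,7S,8R)-3,7-dimethyl-8,9-bis(triethylsilyloxy)non-1-en-3-ol | CC[Si](CC)(CC)OC[C@H](O[Si](CC)(CC)CC)[C@@H](C)CCC[C@@](C)(O)C=C | intermediate
20 | (2R,3S,7R)-7-hydroxy-3,7-dimethyl-2-(triethylsilyloxy)non-8-enal | O=C[C@H](O[Si](CC)(CC)CC)[C@@H](C)CCC[C@@](C)(O)C=C | intermediate
21 | methyl (2Z,5E,8E,10R,14S,15R)-2-(bromomethyl)-10-hydroxy-6,10,14-trimethyl-16-oxo-15-(triethylsilyloxy)hexadeca-2,5,8-trienoate | O=C[C@H](O[Si](CC)(CC)CC)[C@@H](C)CCC[C@@](C)(O)/C=C/C/C(C)=C/C/C=C(\CBr)C(=O)OC | intermediate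
22 | methyl (2Z,5E,8E,10R,14S,15R)-2-(bromomethyl)-10,15-dihydroxy-6,10,14-trimethyl-16-oxohexadeca-2,5,8-trienoate | O=C[C@H](O)[C@@H](C)CCC[C@@](C)(O)/C=C/C/C(C)=C/C/C=C(\CBr)C(=O)OC | intermediate
23 | allylindium derived from 22, drawn as the monoallylindium dibromide (Z form; E and Z interconvert) | O=C[C@H](O)[C@@H](C)CCC[C@@](C)(O)/C=C/C/C(C)=C/C/C=C(\C[In](Br)Br)C(=O)OC | intermediate
24 | methyl 2-[(1S,2R,3R,4S,8R,9E,12E)-2,3,8-trihydroxy-4,8,12-trimethylcyclotetradeca-9,12-dien-1-yl]prop-2-enoate | O[C@H]1[C@H](O)[C@@H](C)CCC[C@@](C)(O)/C=C/C/C(C)=C/C[C@H]1C(=C)C(=O)OC | intermediate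
25 | (1S,3E,6E,8R,12S,13R,14R)-8,13-dihydroxycembra-3,6,15(17)-trien-16,14-olide | C=C1C(=O)O[C@H]2[C@H](O)[C@@H](C)CCC[C@@](C)(O)/C=C/C/C(C)=C/C[C@@H]12 | intermediate
26 | (1S,3E,6E,8R,12S,13R,14R)-13-acetoxy-8-hydroxycembra-3,6,15(17)-trien-16,14-olide | C=C1C(=O)O[C@H]2[C@H](OC(C)=O)[C@@H](C)CCC[C@@](C)(O)/C=C/C/C(C)=C/C[C@@H]12 | intermediate
27 | (1S,3R,4R,6E,8R,12S,13R,14R)-13-acetoxy-3,4-epoxy-8-hydroxycembra-6,15(17)-dien-16,14-olide (CNP0202356.3) | C=C1C(=O)O[C@H]2[C@H](OC(C)=O)[C@@H](C)CCC[C@@](C)(O)/C=C/C[C@@]3(C)O[C@@H]3C[C@@H]12 | target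

## Step count and least certain steps

Total step count: 17.
Longest linear sequence: 13 steps (10 to 27, steps 5–17). The branch from 1 to 9 has 4 steps.

**Step 15 (key step).**
- *What may go wrong.*
  - Bimolecular allylation (oligomer formation) or slow protonolysis of the allylindium may compete with a ring closure that has no conformational help.
  - The tether may disturb the chelated chair. That would mean poor facial selectivity at C14 or attack through the unsubstituted terminus C17.
  - After ring closure, the acyl group may transfer to O13.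
- *Fallback (sets out from 20 and 9, comes back at 25).* Compound 20 is desilylated with buffered HF·pyridine to (2R,3S,7R)-2,7-dihydroxy-3,7-dimethylnon-8-enal F1. F1 is coupled intermolecularly with 9 by indium in aqueous THF, the setting in which the chelation-controlled syn,syn outcome has its closest precedent. Lactonisation gives the seco-diene lactone F2. The ring is then closed at C6=C7 by ring-closing metathesis at high dilution, which gives 25.

**Step 17.**
- *What may go wrong.*
  - Facial selectivity will be poor if the preferred ring conformation shields the face that the catalyst demands.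
  - C6=C7 may be oxidised in competition.
  - The acetate or lactone may hydrolyse slowly in the basic buffer.
- *Fallback (sets out from 8, comes back at 27).* The epoxide is installed on the open chain, where catalyst control is not opposed by a ring.
  - Shi epoxidation of 8 gives the epoxy carbinol F3 (both C1 epimers, which do not matter).
  - NBS/Me2S converts F3 into the epoxy bromide F4.
  - Cross metathesis of F4 with 20 gives F5, and buffered HF·pyridine gives the hydroxy aldehyde F6.
  - The indium macrocyclisation of F6 gives the epoxy hydroxy lactone F7.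
  - Acetylation of F7 gives 27.

**Step 13.**
- *What may go wrong.*
  - Turnover may be slow at the hindered vinyl carbinol while 9 homodimerises.
  - Ruthenium hydrides may cause migration of the skipped diene.
  - The α-silyloxy aldehyde may erode during the long heating.
- *Fallback (sets out from 19 and 9, comes back at 21).* The aldehyde is kept out of the metathesis. The robust bis-silyl ether 19 is crossed with 9 to give F8. The primary silyl ether of F8 is cleaved selectively with buffered HF·pyridine at low temperature to give the primary alcohol F9. Dess–Martin oxidation of F9 gives 21.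

**Step 3 (together with step 2).**
- *What may go wrong.*
  - C3=C4 of 5 may migrate into conjugation on the Lewis-acidic aluminium species.
  - Residual hydride may reduce 5 before the vinylalane adds.
- *Fallback (sets out from 5, comes back at 8).* The vinyl-metal addition is replaced by a fast low-temperature aldol reaction with an acrylate α-anion equivalent. The lithium enolate of commercial methyl 3-(dimethylamino)propanoate (LDA, THF, −78 °C) adds to 5 to give the amino alcohol F10. Methyl iodide converts F10 into the ammonium salt F11, and DBU-induced elimination gives 8.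

## Further compounds

F1 | step 15 | (2R,3S,7R)-2,7-dihydroxy-3,7-dimethylnon-8-enal | O=C[C@H](O)[C@@H](C)CCC[C@@](C)(O)C=C
F2 | step 15 | (4S,5R)-5-[(1R,2S,6R)-1,6-dihydroxy-2,6-dimethyloct-7-en-1-yl]-4-[(2E)-3-methylhexa-2,5-dien-1-yl]-3-methylideneoxolan-2-one | C=C1C(=O)O[C@@H]([C@H](O)[C@@H](C)CCC[C@@](C)(O)C=C)[C@H]1C/C=C(\C)CC=C
F3 | step 17 | methyl 3-hydroxy-2-methylidene-4-[(2R,3R)-3-methyl-3-(prop-2-en-1-yl)oxiran-2-yl]butanoate (both carbinol epimers) | C=CC[C@@]1(C)O[C@@H]1CC(O)C(=C)C(=O)OC
F4 | step 17 | methyl (2Z)-2-(bromomethyl)-4-[(2R,3R)-3-methyl-3-(prop-2-en-1-yl)oxiran-2-yl]but-2-enoate | C=CC[C@@]1(C)O[C@@H]1C/C=C(\CBr)C(=O)OC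
F5 | step 17 | 5,6-epoxide of 21, (5R,6R) in the chain numbering of 21 (C3/C4 in cembrane numbering) | O=C[C@H](O[Si](CC)(CC)CC)[C@@H](C)CCC[C@@](C)(O)/C=C/C[C@@]1(C)O[C@@H]1C/C=C(\CBr)C(=O)OC
F6 | step 17 | 5,6-epoxide of 22, (5R,6R) in the chain numbering of 22 | O=C[C@H](O)[C@@H](C)CCC[C@@](C)(O)/C=C/C[C@@]1(C)O[C@@H]1C/C=C(\CBr)C(=O)OC
F7 | step 17 | (1S,3R,4R,6E,8R,12S,13R,14R)-3,4-epoxy-8,13-dihydroxycembra-6,15(17)-dien-16,14-olide | C=C1C(=O)O[C@H]2[C@H](O)[C@@H](C)CCC[C@@](C)(O)/C=C/C[C@@]3(C)O[C@@H]3C[C@@H]12
F8 | step 13 | methyl (2Z,5E,8E,10R,14S,15R)-2-(bromomethyl)-10-hydroxy-6,10,14-trimethyl-15,16-bis(triethylsilyloxy)hexadeca-2,5,8-trienoate | CC[Si](CC)(CC)OC[C@H](O[Si](CC)(CC)CC)[C@@H](C)CCC[C@@](C)(O)/C=C/C/C(C)=C/C/C=C(\CBr)C(=O)OC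
F9 | step 13 | methyl (2Z,5E,8E,10R,14S,15R)-2-(bromomethyl)-10,16-dihydroxy-6,10,14-trimethyl-15-(triethylsilyloxy)hexadeca-2,5,8-trienoate | OC[C@H](O[Si](CC)(CC)CC)[C@@H](C)CCC[C@@](C)(O)/C=C/C/C(C)=C/C/C=C(\CBr)C(=O)OC
F10 | step 3 | methyl (5E)-2-[(dimethylamino)methyl]-3-hydroxy-6-methylnona-5,8-dienoate (diastereomer mixture, racemic) | C=CC/C(C)=C/CC(O)C(CN(C)C)C(=O)OC
F11 | step 3 | [(5E)-3-hydroxy-2-(methoxycarbonyl)-6-methylnona-5,8-dien-1-yl]trimethylammonium iodide | C=CC/C(C)=C/CC(O)C(C[N+](C)(C)C)C(=O)OC.[I-]
A1 | alternative 1 | (4S,5R)-5-[(1R,2S,6R)-1-acetoxy-6-hydroxy-2,6-dimethyloct-7-en-1-yl]-4-{[(2R,3R)-3-methyl-3-(prop-2-en-1-yl)oxiran-2-yl]methyl}-3-methylideneoxolan-2-one | C=C1C(=O)O[C@@H]([C@H](OC(C)=O)[C@@H](C)CCC[C@@](C)(O)C=C)[C@H]1C[C@H]2O[C@]2(C)CC=C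
A2 | alternative 2 | seco-13,14-dialdehyde: methyl (5E,8E)-3-formyl-10-hydroxy-6,10,14-trimethyl-2-methylidene-15-oxopentadeca-5,8-dienoate with the C1, C8 and C12 configurations of 27 | O=C[C@@H](C)CCC[C@@](C)(O)/C=C/C/C(C)=C/C[C@H](C=O)C(=C)C(=O)OC
A3 | alternative 3 | (1S,3R,4R,7E,12S,13R,14R)-13-acetoxy-3,4-epoxycembra-7,15(17)-dien-16,14-olide | C=C1C(=O)O[C@H]2[C@H](OC(C)=O)[C@@H](C)CCC/C(C)=C/CC[C@@]3(C)O[C@@H]3C[C@@H]12
A4 | alternative 3 | (1S,3R,4R,6E,8R,12S,13R,14R)-13-acetoxy-3,4-epoxy-8-hydroperoxycembra-6,15(17)-dien-16,14-olide | C=C1C(=O)O[C@H]2[C@H](OC(C)=O)[C@@H](C)CCC[C@@](C)(OO)/C=C/C[C@@]3(C)O[C@@H]3C[C@@H]12
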